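Take what is left: at 40 h, Tuesday's run still holds a share 30.0 % of its substrate charge, and Thursday's flask, with the same charge, is asked about at 120 h.

| flask | substrate | partner | free catalyst | time |
|---|---|---|---|---|
| Tuesday's | 150 mM | 375 mM | 0.750 mM |  |
| Saturday's | 90.0 mM | 315 mM | 0.750 mM |  |
| Wednesday's | 150 mM | 375 mM | 1.50 mM |  |
| Thursday's | 150 mM | 375 mM | 0.750 mM | 120 h |

| run | time / h | [substrate] / mM |
|---|---|---|
| Tuesday's run | 6.7 | 75.4 |
| Tuesday's run | 13 | 62.3 |
| Tuesday's run | 20 | 56.8 |
| Tuesday's run | 27 | 55.6 |
| Tuesday's run | 33 | 49.9 |
| Tuesday's run | 40 | 45.0 |
| Saturday's run | 6.7 | 45.3 |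
| Saturday's run | 13 | 42.0 |
| Saturday's run | 20 | 35.3 |
| Saturday's run | 27 | 34.6 |
| Saturday's run | 33 | 28.0 |
| Saturday's run | 40 | 28.6 |
| Wednesday's run | 6.7 | 19.8 |
| Wednesday's run | 13 | 23.0 |
| Wednesday's run | 20 | 18.7 |
| Wednesday's run | 27 | 15.3 |
| Wednesday's run | 33 | 12.9 |
| Wednesday's run | 40 | 10.1 |

(each reading ± 2 mM)

- how the opening rate goes with [free catalyst] round the charge of the Tuesday's run: the exponent of the rate at two percent of substrate gone to product
- the Saturday's run starts with 60.0 mM less of substrate and of partner than the Tuesday's run, and with no product. Compared where both hold the same amount of substrate, once fifteen percent of what the Saturday's run was charged with has turned into product, is the Saturday's run faster, slower or alike (within a tenth)?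
- substrate in the Thursday's run at 120 h, as a share of the substrate charged

- Overall: substrate + partner -> product, with free catalyst as catalyst.
- Constant volume, constant temperature.
- An order is taken over about fifteen percent of the charge, up and down.

Two people stand at the board. The first, who made the forecast, starts from the comparison at equal substrate: near the middle of Tuesday's fall, Saturday's run loses about 7 mM/h and Tuesday's about 2 mM/h. She reads this as "product inhibition is the likely cause", so for her the tail keeps slowing as product builds. She writes 1.5 for the exponent, faster for the comparison and 14 % for Thursday's share.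

The second, whose reckoning this is, replaces Tuesday's tail by one mean. Call it the tail constant, the fraction of the remaining substrate lost per hour, averaged from the reading at 6.7 h to the one at 40 h: 0.0155 h⁻¹. In Tuesday's run at 40 h, partner still stands at 72.0 % of its charge and outnumbers substrate, so a pseudo-first-order picture is a fair one to try.

Now check the error of that mean by splitting Tuesday's tail in two ways. Cut at 27 h, the earlier stretch gives 0.0150 h⁻¹ and the later one 0.0163 h⁻¹. Cut at 20 h, the earlier stretch gives 0.0213 h⁻¹ and the later one 0.0116 h⁻¹. The later figure is higher than the earlier with the first cut and lower with the second, so readings with a scatter of 2 mM do not tell whether Tuesday's tail slows.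

Carried from 40 h to 120 h, the tail constant leaves a share of 8.68 %, and the later stretches of the two cuts give 8.14 % and 11.9 %. The forecast's 14 % would need a mean constant of 0.00953 h⁻¹, lower than the figure of any stretch above. On the other two questions the second person has no reckoning and lets her values stand.

    2 free catalyst ⇌ catalyst dimer, settled at all times (1250 M⁻¹)
    catalyst dimer + substrate + partner → product + catalyst dimer (6300 M⁻² h⁻¹)
    free catalyst + partner → spent catalyst + partner (2.261 M⁻¹ h⁻¹)
    substrate + partner → product (0.05832 M⁻¹ h⁻¹)

Thursday's run holds 8.90 % of its charge at 120 h; the exponent comes to 1.3, and Saturday's run is faster. The forecast's view keeps the opening of the flask: at equal substrate, at the point asked about, Saturday's rate is 13 times Tuesday's, so there a rate depends on what went before. Between Tuesday's last reading and Thursday's answer the mean constant is 0.0152 h⁻¹. In Saturday's run, product comes to half the charge at 6.91 h; the tail constant from there gives a share of 29.9 % at 40 h, where the reading is 31.8 %.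

The data were computed with made-up constants; scatter was added.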